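Ring A is disconnected across C1–C10 and C4–C5 (labdane numbering), a retro-Diels–Alder cut to 4-methylpenta-1,3-diene and 2-methoxy-6-methyl-1,4-benzoquinone. One catalytic enantioselective cycloaddition closes ring A, fixes quaternary C10, delivers the C4 gem-dimethyl group and leaves a C2=C3 alkene from which the axial 3α-acetoxy group is made. The feature exploited is that ring A bears exactly this C10-methyl/C4-dimethyl/C3-oxygen pattern, while ring B carbons C6, C8 and C9 come from oxygenated quinone carbons, which allow attachment of the linalool-derived C11–C16 chain at C9 and formation of the 8(17)-methylene. The precursor is a simple quinone whose methoxy group switches off its second double bond.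

Key step: step 2

Assumption: the sense of induction in step 2 is taken from the accepted α-C–H···O binding model of oxazaborolidinium–quinone complexes, which predicts that the (R)-catalyst gives the (8aS) adduct (otherwise the enantiomeric catalyst is used); labdane numbering with α/β descriptors (C10 methyl β) is used for all ring compounds, and commercial (S)-linalool is taken to be of high enantiomeric purity.

Step 1
Reactants: 1 2-methoxy-6-methylphenol
Product: 2 2-methoxy-6-methyl-1,4-benzoquinone
Conditions: ON(SO3K)2 (2.2 equiv), KH2PO4, H2O/acetone, 0 °C → rt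
Reagents that add atoms: potassium nitrosodisulfonate, [K+].[K+].[O-]S(=O)(=O)N([O])S(=O)(=O)[O-]
Why: Teuber oxidation, in which the phenoxyl radical is trapped at the free para position by a second nitroxyl radical and loss of imidodisulfonate gives the para-quinone.

Step 2
Reactants: 2 2-methoxy-6-methyl-1,4-benzoquinone and 3 4-methylpenta-1,3-diene
Product: 4 cis adduct (4aR,8aS)-2-methoxy-5,5,8a-trimethyl-4a,5,8,8a-tetrahydronaphthalene-1,4-dione
Conditions: (3aR)-1-(2-methylphenyl)-3,3-diphenyltetrahydro-1H,3H-pyrrolo[1,2-c][1,3,2]oxazaborole (20 mol %), (CF3SO2)2NH (18 mol %), 3 (5 equiv), CH2Cl2, −78 → −40 °C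
Reagents that add atoms: none
Why: The reaction is a concerted but asynchronous, Lewis-acid-accelerated [4+2] cycloaddition, the closest known type being the enantioselective Diels–Alder reaction of substituted 1,4-benzoquinones under chiral cationic oxazaborolidine catalysis. Ring A is closed in cycloaddition mode as a cyclohexene, the C1–C10 and C4–C5 bonds forming on the same face of the C5=C10 bond, so the product is cis-fused. Only C5=C10 can act as dienophile, because the methoxy substituent turns C7=C8 into an electron-rich vinylogous ester. Coordination of the boron cation to O6, the carbonyl oxygen made more basic by the methoxy group, polarises the dienophile so that C10 accepts the CH2 terminus of the diene, which is also the sterically easier orientation since C4 and C10 do not become neighbours. C10 is set by the catalyst, whose contact between the ring oxygen and H-5 holds the quinone over one aryl group so that the diene adds to the open face, whereas C5 follows from the suprafacial addition and is inverted in step 3. The main liability is the diene, whose Z-terminal methyl raises the energy of the s-cis conformer, and this is countered with excess diene, low temperature and the triflimide-activated catalyst.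

Step 3
Reactants: 4 cis adduct (4aR,8aS)-2-methoxy-5,5,8a-trimethyl-4a,5,8,8a-tetrahydronaphthalene-1,4-dione
Product: 6 trans adduct (4aS,8aS)-2-methoxy-5,5,8a-trimethyl-4a,5,8,8a-tetrahydronaphthalene-1,4-dione, via potassium dienolate 5 (not isolated)
Conditions: KN(SiMe3)2 (1.1 equiv), THF, −78 °C; then AcOH (2 equiv), −78 °C → rt
Reagents that add atoms: none
Why: Enolate formation and kinetic C-protonation, in which H-5 is the only acidic hydrogen and the planar C5=C6 enolate 5 is protonated from the α face, opposite the axial C10 and 4β methyl groups that flank C5, to give the 5α-H trans-fused isomer.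

Step 4
Reactants: 6 trans adduct (4aS,8aS)-2-methoxy-5,5,8a-trimethyl-4a,5,8,8a-tetrahydronaphthalene-1,4-dione
Product: 7 2α,3α-epoxide of 6 (epoxide oxygen trans to the C10 methyl)
Conditions: mCPBA (1.2 equiv), NaHCO3, CH2Cl2, 0 °C → rt
Reagents that add atoms: 3-chloroperoxybenzoic acid, OOC(=O)c1cccc(Cl)c1
Why: Prilezhaev epoxidation, in which the isolated C2=C3 bond reacts in preference to the electron-poor enedione alkene and the peracid approaches from the α face because the axial C10 and 4β methyl groups shield the β face, setting C2 and C3.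

Step 5
Reactants: 8 (S)-linalool
Product: 9 tert-butyl{[(3S)-3,7-dimethylocta-1,6-dien-3-yl]oxy}dimethylsilane
Conditions: TBSOTf (1.3 equiv), 2,6-lutidine, CH2Cl2, 0 °C → rt
Reagents that add atoms: tert-butyldimethylsilyl trifluoromethanesulfonate, CC(C)(C)[Si](C)(C)OS(=O)(=O)C(F)(F)F
Why: Silylation of a tertiary alcohol with a silyl triflate and a hindered pyridine base, which leaves the carbinol stereocenter untouched.

Step 6
Reactants: 9 tert-butyl{[(3S)-3,7-dimethylocta-1,6-dien-3-yl]oxy}dimethylsilane
Product: 11 (4S)-4-(tert-butyldimethylsilyloxy)-4-methylhex-5-enoic acid, via aldehyde 10 (not isolated)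
Conditions: O3, CH2Cl2/MeOH, −78 °C (Sudan Red 7B end point); Me2S, −78 °C → rt; then NaClO2, NaH2PO4, 2-methylbut-2-ene, t-BuOH/H2O, 0 °C → rt
Reagents that add atoms: ozone, [O-][O+]=O; sodium chlorite, [Na+].[O-]Cl=O
Why: Ozonolysis, selective for the electron-rich trisubstituted alkene over the vinyl group, followed by Pinnick oxidation of the crude aldehyde 10.

Step 7
Reactants: 11 (4S)-4-(tert-butyldimethylsilyloxy)-4-methylhex-5-enoic acid
Product: 13 tert-butyl{[(3S)-5-iodo-3-methylpent-1-en-3-yl]oxy}dimethylsilane, via Barton ester 12 (not isolated)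
Conditions: N-hydroxypyridine-2-thione, DCC, DMAP (cat.), CH2Cl2, rt, dark; then CHI3 (1.5 equiv), PhH, hν (tungsten lamp), rt → 60 °C
Reagents that add atoms: iodoform, IC(I)I
Why: Barton decarboxylation with iodoform as iodine-atom donor, which removes the one carbon that linalool carries in excess of the C11–C12 bridge and leaves a primary iodide whose radical precursor is remote from the C13 stereocenter.

Step 8
Reactants: 13 tert-butyl{[(3S)-5-iodo-3-methylpent-1-en-3-yl]oxy}dimethylsilane and 7 2α,3α-epoxide of 6
Product: 16 C9 carbinol (13S)-13-(tert-butyldimethylsilyloxy)-2α,3α-epoxy-9β-hydroxy-8-methoxy-17-norlabda-7,14-dien-6-one (side chain on the α face), via alkyllithium 14 (not isolated), via alkylcerium dichloride 15 (not isolated)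
Conditions: 13 (1.5 equiv), t-BuLi (3.1 equiv), Et2O, −78 °C; CeCl3 (anhydrous), THF, −78 °C; then 7, −78 → −40 °C
Reagents that add atoms: none
Why: Iodine–lithium exchange, transmetallation to the weakly basic organocerium and 1,2-addition to a ketone, in which C9 is the more electrophilic carbonyl (C6 is a vinylogous ester carbonyl shielded by the gem-dimethyl-bearing C5) and the reagent enters from the α face anti to the axial C10 methyl, giving a C9 configuration that is erased in step 11.

Step 9
Reactants: 16 C9 carbinol (13S)-13-(tert-butyldimethylsilyloxy)-2α,3α-epoxy-9β-hydroxy-8-methoxy-17-norlabda-7,14-dien-6-one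
Product: 18 (13S)-13-(tert-butyldimethylsilyloxy)-3α,9β-dihydroxy-17-norlabda-6,14-dien-8-one, via triol 17 (not isolated)
Conditions: LiAlH4 (5 equiv), THF, 0 °C → reflux; then 1 M HCl, THF, 0 °C → rt
Reagents that add atoms: water, O
Why: Hydride reduction with Fürst–Plattner (trans-diaxial) epoxide opening and then Stork–Danheiser transposition, in which hydride attacks C2 axially from the β face so that oxygen stays on C3 as the axial 3α-alcohol, C6 is reduced to the allylic alcohol of triol 17, and aqueous acid hydrolyses the enol ether with loss of the C6 hydroxyl to give the C8 ketone conjugated with C6=C7.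

Step 10
Reactants: 18 (13S)-13-(tert-butyldimethylsilyloxy)-3α,9β-dihydroxy-17-norlabda-6,14-dien-8-one
Product: 19 (13S)-13-(tert-butyldimethylsilyloxy)-3α,9β-dihydroxy-17-norlabd-14-en-8-one
Conditions: [(Ph3P)CuH]6 (0.5 equiv), H2O (5 equiv), toluene/THF, rt
Reagents that add atoms: none
Why: Conjugate (1,4) reduction of an enone by a phosphine-stabilised copper hydride, which leaves the isolated vinyl group, the ketone and the free hydroxyl groups untouched and creates no stereocenter.

Step 11
Reactants: 19 (13S)-13-(tert-butyldimethylsilyloxy)-3α,9β-dihydroxy-17-norlabd-14-en-8-one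
Product: 21 (13S)-13-(tert-butyldimethylsilyloxy)-3α-hydroxy-17-norlabd-14-en-8-one (9α-H), via samarium enolate 20 (not isolated)
Conditions: SmI2 (3 equiv), MeOH (10 equiv), THF, −78 °C → rt
Reagents that add atoms: none
Why: SmI2 reductive cleavage of an α-hydroxy ketone through the ketyl, in which enolate 20 is protonated at C9 from the α face anti to the axial C10 methyl, placing the side chain equatorial (9α-H), the arrangement that is also thermodynamically preferred.

Step 12
Reactants: 21 (13S)-13-(tert-butyldimethylsilyloxy)-3α-hydroxy-17-norlabd-14-en-8-one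
Product: 22 (13S)-13-(tert-butyldimethylsilyloxy)labda-8(17),14-dien-3α-ol
Conditions: Ph3PCH3Br (5 equiv), KOC(CH3)3 (4.8 equiv), toluene, rt → 80 °C
Reagents that add atoms: methyltriphenylphosphonium bromide, C[P+](c1ccccc1)(c1ccccc1)c1ccccc1.[Br-]
Why: Wittig methylenation of the C8 ketone with excess ylide (the 3-hydroxyl consumes one equivalent), under which any C9 epimer equilibrates to the equatorial side-chain isomer before olefination.

Step 13
Reactants: 22 (13S)-13-(tert-butyldimethylsilyloxy)labda-8(17),14-dien-3α-ol
Product: 23 (13S)-labda-8(17),14-diene-3α,13-diol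
Conditions: Bu4NF (3 equiv), THF, 50 °C
Reagents that add atoms: none
Why: Fluoride-induced cleavage of the tertiary silyl ether, driven by Si–F bond formation, with no stereocenter touched.

Step 14
Reactants: 23 (13S)-labda-8(17),14-diene-3α,13-diol
Product: 24 (13S)-labda-8(17),14-diene-3α,13-diyl diacetate
Conditions: Ac2O (8 equiv), Et3N, DMAP (1 equiv), CH2Cl2, rt → 40 °C
Reagents that add atoms: acetic anhydride, CC(=O)OC(C)=O
Why: DMAP-catalysed (Steglich-type) acyl transfer, which esterifies the axial secondary and the tertiary allylic alcohol without ionising either C–O bond, so both configurations are retained.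

Compound list
1 | 2-methoxy-6-methylphenol | COc1cccc(C)c1O | starting material
2 | 2-methoxy-6-methyl-1,4-benzoquinone | COC1=CC(=O)C=C(C)C1=O | intermediate
3 | 4-methylpenta-1,3-diene | C=CC=C(C)C | starting material
4 | cis adduct, (4aR,8aS)-2-methoxy-5,5,8a-trimethyl-4a,5,8,8a-tetrahydronaphthalene-1,4-dione (10β-CH3, 5β-H) | COC1=CC(=O)[C@@H]2C(C)(C)C=CC[C@]2(C)C1=O | intermediate
5 | potassium C5=C6 dienolate of 4 | COC1=CC([O-])=C2C(C)(C)C=CC[C@]2(C)C1=O.[K+] | intermediate
6 | trans adduct, (4aS,8aS)-2-methoxy-5,5,8a-trimethyl-4a,5,8,8a-tetrahydronaphthalene-1,4-dione (10β-CH3, 5α-H) | COC1=CC(=O)[C@H]2C(C)(C)C=CC[C@]2(C)C1=O | intermediate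
7 | 2α,3α-epoxide of 6 | COC1=CC(=O)[C@H]2C(C)(C)[C@@H]3O[C@@H]3C[C@]2(C)C1=O | intermediate
8 | (S)-linalool, (3S)-3,7-dimethylocta-1,6-dien-3-ol | C=C[C@](C)(CCC=C(C)C)O | starting material
9 | tert-butyl{[(3S)-3,7-dimethylocta-1,6-dien-3-yl]oxy}dimethylsilane | C=C[C@](C)(CCC=C(C)C)O[Si](C)(C)C(C)(C)C | intermediate
10 | (4S)-4-(tert-butyldimethylsilyloxy)-4-methylhex-5-enal | C=C[C@](C)(CCC=O)O[Si](C)(C)C(C)(C)C | intermediate
11 | (4S)-4-(tert-butyldimethylsilyloxy)-4-methylhex-5-enoic acid | C=C[C@](C)(CCC(=O)O)O[Si](C)(C)C(C)(C)C | intermediate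
12 | Barton ester, 1-{[(4S)-4-(tert-butyldimethylsilyloxy)-4-methylhex-5-enoyl]oxy}pyridine-2(1H)-thione | C=C[C@](C)(CCC(=O)On1ccccc1=S)O[Si](C)(C)C(C)(C)C | intermediate
13 | tert-butyl{[(3S)-5-iodo-3-methylpent-1-en-3-yl]oxy}dimethylsilane | C=C[C@](C)(CCI)O[Si](C)(C)C(C)(C)C | intermediate
14 | [(3S)-3-(tert-butyldimethylsilyloxy)-3-methylpent-4-en-1-yl]lithium | C=C[C@](C)(CC[Li])O[Si](C)(C)C(C)(C)C | intermediate
15 | dichloro[(3S)-3-(tert-butyldimethylsilyloxy)-3-methylpent-4-en-1-yl]cerium | C=C[C@](C)(CC[Ce](Cl)Cl)O[Si](C)(C)C(C)(C)C | intermediate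
16 | (13S)-13-(tert-butyldimethylsilyloxy)-2α,3α-epoxy-9β-hydroxy-8-methoxy-17-norlabda-7,14-dien-6-one (side chain 9α) | COC1=CC(=O)[C@H]2C(C)(C)[C@@H]3O[C@@H]3C[C@]2(C)[C@]1(O)CC[C@@](C)(C=C)O[Si](C)(C)C(C)(C)C | intermediate
17 | (13S)-13-(tert-butyldimethylsilyloxy)-8-methoxy-17-norlabda-7,14-diene-3α,6β,9β-triol | COC1=C[C@@H](O)[C@H]2C(C)(C)[C@H](O)CC[C@]2(C)[C@]1(O)CC[C@@](C)(C=C)O[Si](C)(C)C(C)(C)C | intermediate
18 | (13S)-13-(tert-butyldimethylsilyloxy)-3α,9β-dihydroxy-17-norlabda-6,14-dien-8-one | O=C1C=C[C@H]2C(C)(C)[C@H](O)CC[C@]2(C)[C@]1(O)CC[C@@](C)(C=C)O[Si](C)(C)C(C)(C)C | intermediate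
19 | (13S)-13-(tert-butyldimethylsilyloxy)-3α,9β-dihydroxy-17-norlabd-14-en-8-one | O=C1CC[C@H]2C(C)(C)[C@H](O)CC[C@]2(C)[C@]1(O)CC[C@@](C)(C=C)O[Si](C)(C)C(C)(C)C | intermediate
20 | samarium C8=C9 enolate (diiodosamarium enolate of 21) | I[Sm](I)OC=1CC[C@H]2C(C)(C)[C@H](O)CC[C@]2(C)C=1CC[C@@](C)(C=C)O[Si](C)(C)C(C)(C)C | intermediate
21 | (13S)-13-(tert-butyldimethylsilyloxy)-3α-hydroxy-17-norlabd-14-en-8-one (9α-H) | O=C1CC[C@H]2C(C)(C)[C@H](O)CC[C@]2(C)[C@H]1CC[C@@](C)(C=C)O[Si](C)(C)C(C)(C)C | intermediate
22 | (13S)-13-(tert-butyldimethylsilyloxy)labda-8(17),14-dien-3α-ol | C=C1CC[C@H]2C(C)(C)[C@H](O)CC[C@]2(C)[C@H]1CC[C@@](C)(C=C)O[Si](C)(C)C(C)(C)C | intermediate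
23 | (13S)-labda-8(17),14-diene-3α,13-diol | C=C1CC[C@H]2C(C)(C)[C@H](O)CC[C@]2(C)[C@H]1CC[C@@](C)(C=C)O | intermediate
24 | (13S)-labda-8(17),14-diene-3α,13-diyl diacetate (5α-H, 9α-H, 10β-CH3) | C=C[C@](C)(CC[C@H]1C(=C)CC[C@H]2C(C)(C)[C@H](OC(C)=O)CC[C@]12C)OC(C)=O | target

Total step count: 14. Longest linear sequence: 11 steps (steps 1–4 and 8–14, from 1); the side-chain branch (steps 5–7) joins at step 8.

Steps most likely to fail

1. Step 2. The cycloaddition may be too slow because the Z-terminal methyl of the diene disfavours the s-cis conformer. Acid-induced oligomerisation of the diene or stepwise cationic addition (cyclobutane or ene-type products) could then outrun the concerted pathway, and enantioface discrimination may be incomplete. Fallback: setting out from 2 and 3, the cycloaddition is run with an achiral Lewis acid (BF3·OEt2, 1 equiv, CH2Cl2, −20 → 0 °C), which binds the same vinylogous-ester oxygen and so keeps the regiochemistry. This gives racemic material, that is 4 together with an equal amount of its mirror image, the (4aS,8aR)-adduct F1. Preparative chromatography on a chiral stationary phase removes F1, and the route is rejoined at 4; asymmetric induction is thus replaced by resolution.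

2. Step 3. The dienolate may be protonated on oxygen and then ketonise under equilibrating conditions, or the C-protonation may discriminate poorly between the faces. Either would return mainly the cis-fused isomer, and since the cis and trans enediones are expected to be close in energy, equilibration cannot be relied on to correct this. Fallback: setting out from 4, enolate 5 is quenched with N-bromosuccinimide (THF, −78 °C) to give the 5α-bromo enedione F2. Radical dehalogenation (Bu3SnH, AIBN, PhH, 80 °C) then delivers hydrogen irreversibly from the stannane to the planar C5 radical on the α face, and the route is rejoined at 6.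

3. Step 8. The organometallic may attack the C6 carbonyl or add in conjugate fashion at C7, it may enolise C5, or conversion at the neopentyl C9 carbonyl may stall. Fallback: setting out from 7, the C6 ketone is masked (KN(SiMe3)2, THF, −78 °C; Et3SiCl) as the triethylsilyl dienol ether F3, which leaves C9 as the only carbonyl. Addition of 15 (THF, −78 °C) gives the carbinol F4. Bu4NF/AcOH (THF, 0 °C) then removes the enol silyl group with protonation at C5 from the α face, and the route is rejoined at 16; a C9 epimer, if formed, converges at 21.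

Further compounds
F1 | step 2 | (4aS,8aR)-2-methoxy-5,5,8a-trimethyl-4a,5,8,8a-tetrahydronaphthalene-1,4-dione (mirror image of 4) | COC1=CC(=O)[C@H]2C(C)(C)C=CC[C@@]2(C)C1=O
F2 | step 3 | 5α-bromo enedione (4a-bromo derivative of 6, bromine trans to the C10 methyl) | COC1=CC(=O)[C@@]2(Br)C(C)(C)C=CC[C@]2(C)C1=O
F3 | step 8 | triethylsilyl dienol ether of 7 (6-triethylsilyloxy-5,7-diene, 2α,3α-epoxide) | COC1=CC(O[Si](CC)(CC)CC)=C2C(C)(C)[C@@H]3O[C@@H]3C[C@]2(C)C1=O
F4 | step 8 | C9 carbinol from F3 and 15 (6-triethylsilyloxy-5,7-diene, 9-hydroxy, side chain attached) | COC1=CC(O[Si](CC)(CC)CC)=C2C(C)(C)[C@@H]3O[C@@H]3C[C@]2(C)[C@]1(O)CC[C@@](C)(C=C)O[Si](C)(C)C(C)(C)C
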